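The numbers come from no measurement; no experiment stands behind them.

If a held gas phase feeds a stirred flask of starting material that also slips into a dormant form, how much target stands at the end?

    target → over-reaction product (k1 = 1.2 × 10⁻⁵ s⁻¹)
    starting material ⇌ dormant form (K2 = 13, k2 = 0.024 s⁻¹)
    2 dissolved gas → self-condensation product (k3 = 53 L mol⁻¹ s⁻¹)
    dissolved gas + target → over-reacted product (k4 = 2.1 L mol⁻¹ s⁻¹)
    starting material + dissolved gas → target (k5 = 5.3 L mol⁻¹ s⁻¹)
    gas phase ⇌ dissolved gas, rate k6*(csat - [dissolved gas]) (k6 = 0.096 s⁻¹, csat = 6.4 mM)

starting material 20 mM; gas phase 6.4 mM (held); time 40 s

- south: doubling the transfer coefficient of step 6, all else as stated
- north: doubling the saturation concentration of gas phase, all else as stated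

- where a step has two of a species, its rate is k times that concentration squared, and two are used at each turn
- at the start none of the gas is dissolved
- run time (flask): 40 s

* the target standing at 40 s, as a percentage of the starting material charged
* concentration of dissolved gas in solution at 20 s, in percent of saturation
* the change that raises the amount of target at 40 s, in percent of the starting material charged most ("none" if none brings more than 2 percentage points) (south / north / none)
* amount of target at 40 s, in percent of the starting material charged, after north

I reckoned two extreme flasks. Capture by starting material gave the dissolved gas a half-life of 6.5 s at the charge, short against 40 s, so I set [dissolved gas] where transfer in equals self-condensation plus capture. With starting material held at its charge that level was 1.64 mM. With starting material at zero it was 2.00 mM, and since starting material falls from its charge, I placed the real flask between them after the first seconds.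

At such a steady level capture is pseudo-first-order in starting material. The capture share, the part of the forward loss of starting material that becomes target, k5[dissolved gas]/(k5[dissolved gas]+k2), was 26.5% at the lower level and 30.6% at the upper. In this reckoning starting material fell at 0.0327 s⁻¹, leaving about half at 20 s. With half the charge the level was 1.81 mM, or 28.2% of saturation.

For 40 s I multiplied the share by the fraction lost, then took off the loss of target to over-reacted product, k4[dissolved gas] over half the run. That gave 18.0% at the lower level and 21.0% at the upper, and I committed to the lower figure. In the lower flask, north raised the level to 2.58 mM and south to 2.28 mM. Target came to 25.2% and 23.1%, so north stood higher than south.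

The forecast gave 18.1% (17% to 19.3%), 27.8% (26% to 29.5%), north, and 24.6% (23% to 26%), on the ground that “Doubling saturation doubles the gas supply without doubling the transfer loss term”. My north figure stood above its own.

The flask gave 17.6% target, north as best with 7 percentage points against 5 points for south, and 24.6% after north. Its dissolved gas stood at 27.6% of saturation at 20.0 s. At 40.0 s the flask held 52.4% dormant form, more than its target, and target with over-reacted product came to 26.8% of the starting material lost over the run. The capture share at that moment's 1.85 mM of dissolved gas was 29.0%. For a neighbouring flask left until 1.0 min, all amounts held, the lower share of 26.5% with the same fraction lost and correction gave 20.5%, and that flask held 20.4% target.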